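## Retrosynthetic overview

1. Target 31 ⇐ dimethoxyquinone 29 ⇐ tetramethoxyarene 28 (CAN oxidation, then selective vinylogous-ester hydrolysis).
2. The Δ5 olefin and the C4 gem-dimethyl group ⇐ vinyl triflate 27 ⇐ conjugate methylation of the pulegone-type enone 24. Ring A is closed by intramolecular aldol condensation of diketone 22.
3. Key disconnection C9–C11: γ-selective carbonyl allylation of aldehyde 16 by the allylindium made from bromide 12. This gives the quaternary C9 and an exocyclic C8 methylene, and the C8 methyl follows by OH-directed hydrogenation.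
4. 12 ⇐ (R)-carvone, which is ring B: trans conjugate addition (C10), enol-triflate carbonylation (the C8 methyl carbon), and ozonolysis/Criegee excision of the isopropenyl group (C6–O handle).
5. Ring order: ring B (carvone) → arene attached → ring A (aldol) → quinone last.

Assumption: labels C1–C11 follow the decalin numbering of the target (C4 = CMe2, C5=C6, C8 = CHMe, C9 = quaternary C, C10 = ring-fusion CH, C11 = ArCH2), and centres that are mixtures and are destroyed later carry no stereo mark.

## Route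

Step 1
Reactants: 1 (R)-(−)-carvone; 2 2-(3-chloropropyl)-2-methyl-1,3-dioxolane
Product: 4 {[(3R,5R)-2-methyl-3-[3-(2-methyl-1,3-dioxolan-2-yl)propyl]-5-(prop-1-en-2-yl)cyclohex-1-en-1-yl]oxy}trimethylsilane, via Grignard reagent 3 (not isolated)
Conditions: 2, Mg, cat. BrCH2CH2Br, THF, reflux; then CuBr·SMe2 (5 mol %), HMPA, TMSCl, 1, THF, −78 → −40 °C; Et3N, pentane/aq NaHCO3
Reagents that add atoms: chlorotrimethylsilane C[Si](C)(C)Cl
Why: The Cu-catalysed, TMSCl-accelerated conjugate addition of the Grignard reagent is axial and anti to the isopropenyl group of carvone, which sets C10 trans to it, and the regiodefined enolate is caught as its silyl enol ether.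

Step 2
Reactants: 4 silyl enol ether
Product: 6 (3R,5R)-2-methyl-3-[3-(2-methyl-1,3-dioxolan-2-yl)propyl]-5-(prop-1-en-2-yl)cyclohex-1-en-1-yl trifluoromethanesulfonate, via lithium enolate 5 (not isolated)
Conditions: MeLi, THF, 0 °C; then PhNTf2, −78 °C → rt; aq NH4Cl
Reagents that add atoms: N-phenylbis(trifluoromethanesulfonimide) O=S(=O)(N(c1ccccc1)S(=O)(=O)C(F)(F)F)C(F)(F)F
Why: Si–O cleavage with MeLi releases the tetrasubstituted enolate without equilibration, and its O-sulfonylation (enol triflate synthesis) locks the C8=C9 olefin without touching a stereocentre.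

Step 3
Reactants: 6 vinyl triflate
Product: 7 methyl (3R,5R)-2-methyl-3-[3-(2-methyl-1,3-dioxolan-2-yl)propyl]-5-(prop-1-en-2-yl)cyclohex-1-ene-1-carboxylate
Conditions: Pd(OAc)2 (5 mol %), dppf, CO (1 atm), MeOH, Et3N, DMF, 60 °C
Reagents that add atoms: carbon monoxide [C-]#[O+]; methanol CO
Why: The Pd-catalysed methoxycarbonylation of the vinyl triflate brings in the carbon that becomes the C8 methyl group and makes the ring olefin electron-poor enough to survive ozone.

Step 4
Reactants: 7 enoate
Product: 10 methyl (3R,5R)-5-acetoxy-2-methyl-3-[3-(2-methyl-1,3-dioxolan-2-yl)propyl]cyclohex-1-ene-1-carboxylate, via methoxy hydroperoxide 8 (not isolated), via peracetate 9 (not isolated)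
Conditions: O3, CH2Cl2/MeOH 5:1, −78 °C (Sudan III end point), N2 purge; then Ac2O, Et3N, cat. DMAP, 0 → 40 °C
Reagents that add atoms: ozone [O-][O+]=O; methanol CO
Why: Ozonolysis cleaves only the electron-rich 1,1-disubstituted olefin, methanol traps the carbonyl oxide, and the peracetate undergoes Criegee rearrangement in which the ring carbon migrates with retention, so the C6–O bond takes the place of the old C6–C bond.

Step 5
Reactants: 10 acetoxy ester
Product: 11 (1R,5R)-3-(hydroxymethyl)-4-methyl-5-[3-(2-methyl-1,3-dioxolan-2-yl)propyl]cyclohex-3-en-1-ol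
Conditions: DIBAL-H (6 equiv), CH2Cl2, −78 → 0 °C; Rochelle salt
Reagents that add atoms: none
Why: The hydride reduction turns the enoate into the allylic alcohol (1,2-reduction) and removes the acetate in the same operation while the ketal and both stereocentres are untouched.

Step 6
Reactants: 11 diol
Product: 12 (1R,5R)-3-(bromomethyl)-4-methyl-5-[3-(2-methyl-1,3-dioxolan-2-yl)propyl]cyclohex-3-en-1-ol (used at once)
Conditions: NBS, Me2S, CH2Cl2, −20 → 0 °C
Reagents that add atoms: N-bromosuccinimide O=C1CCC(=O)N1Br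
Why: In the Corey–Kim halogenation only the allylic alkoxysulfonium ion is displaced by bromide, whereas the one on the secondary C6 hydroxyl reverts to the alcohol on work-up.

Step 7
Reactants: 13 1,2,4,5-tetramethoxybenzene
Product: 16 2,3,5,6-tetramethoxybenzaldehyde, via aryllithium 14 (not isolated), via lithium hemiaminal alkoxide 15 (not isolated)
Conditions: n-BuLi, TMEDA, THF, 0 °C; DMF, 0 °C → rt; 1 M HCl
Reagents that add atoms: N,N-dimethylformamide CN(C)C=O
Why: Directed ortho-lithiation at the position flanked by two methoxy groups followed by formylation with DMF can give only one regioisomer because the two free positions are equivalent.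

Step 8
Reactants: 12 allylic bromide; 16 2,3,5,6-tetramethoxybenzaldehyde
Product: 18 (1R,3R,4S)-4-[hydroxy(2,3,5,6-tetramethoxyphenyl)methyl]-4-methyl-5-methylidene-3-[3-(2-methyl-1,3-dioxolan-2-yl)propyl]cyclohexan-1-ol (C11 epimers), via allylindium dibromide 17 (not isolated)
Conditions: In powder, DMF, rt; aq NH4Cl
Reagents that add atoms: none
Why: In this Barbier-type indium carbonyl allylation the allylmetal reacts through its γ-carbon in a cyclic SE2′ transition state, so the C9–C11 bond, the quaternary C9 and the exocyclic C8 methylene form together, and the aldehyde arrives anti to the C10 side chain (pseudoaxial because of A1,2 strain with the C9 methyl), which places C11 trans to that chain.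

Step 9
Reactants: 18 homoallylic alcohol
Product: 19 (1S,3R,4R,5S)-4-[hydroxy(2,3,5,6-tetramethoxyphenyl)methyl]-4,5-dimethyl-3-[3-(2-methyl-1,3-dioxolan-2-yl)propyl]cyclohexan-1-ol
Conditions: [Ir(cod)(PCy3)(py)]PF6 (5 mol %), H2 (1 atm), CH2Cl2, rt
Reagents that add atoms: none
Why: In the hydroxyl-directed hydrogenation with Crabtree's catalyst, iridium bound to the axial C6–OH or the C11–OH delivers H2 to the face opposite the axial C9 methyl, so C8–H forms on the side of C11 and the new methyl is equatorial and cis to the C9 methyl (8S).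

Step 10
Reactants: 19 ketal diol
Product: 20 5-{(1R,2R,3S,5S)-5-hydroxy-2-[hydroxy(2,3,5,6-tetramethoxyphenyl)methyl]-2,3-dimethylcyclohexyl}pentan-2-one
Conditions: PPTS (0.2 equiv), acetone/H2O 9:1, reflux
Reagents that add atoms: water O
Why: The mild acid-catalysed ketal hydrolysis frees the methyl ketone now, because a dioxolane would itself be reduced under the ionic hydrogenation of the next step.

Step 11
Reactants: 20 keto diol
Product: 21 5-{(1R,2R,3S,5S)-5-hydroxy-2,3-dimethyl-2-[(2,3,5,6-tetramethoxyphenyl)methyl]cyclohexyl}pentan-2-one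
Conditions: Et3SiH (5 equiv), TFA (10 equiv), CH2Cl2, −20 → 0 °C; then K2CO3, MeOH
Reagents that add atoms: none
Why: In the ionic hydrogenation only the benzylic hydroxyl ionises (the cation is stabilised by two ortho methoxy groups) and the cation is captured by silane hydride, while the dialkyl ketone, the C6 alcohol and the olefin-free skeleton are inert.

Step 12
Reactants: 21 hydroxy ketone
Product: 22 (3R,4R,5S)-4,5-dimethyl-3-(4-oxopentyl)-4-[(2,3,5,6-tetramethoxyphenyl)methyl]cyclohexan-1-one
Conditions: Dess–Martin periodinane, NaHCO3, CH2Cl2, rt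
Reagents that add atoms: none
Why: The Dess–Martin oxidation of the only remaining alcohol gives the C6 ketone under neutral conditions that leave the electron-rich arene alone.

Step 13
Reactants: 22 diketone
Product: 24 (3S,4R,4aS)-3,4,8-trimethyl-4-[(2,3,5,6-tetramethoxyphenyl)methyl]-3,4,4a,5,6,7-hexahydronaphthalen-1(2H)-one, via ketol 23 (not isolated)
Conditions: KOH, MeOH, reflux
Reagents that add atoms: none
Why: In the intramolecular aldol condensation only attack of C5 on the C4 ketone gives a six-membered ketol that can dehydrate, whereas the bridged bicyclo[3.3.1] ketol from the other mode simply reverts, and none of C8, C9 or C10 is acidic, so ring A closes without epimerisation.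

Step 14
Reactants: 24 tetrasubstituted enone
Product: 25 {[(3S,4R,4aS)-3,4,8,8-tetramethyl-4-[(2,3,5,6-tetramethoxyphenyl)methyl]-2,3,4,4a,5,6,7,8-octahydronaphthalen-1-yl]oxy}trimethylsilane
Conditions: MeMgBr, CuBr·SMe2 (10 mol %), TMSCl, HMPA, THF, −78 → 0 °C
Reagents that add atoms: methylmagnesium bromide C[Mg]Br; chlorotrimethylsilane C[Si](C)(C)Cl
Why: The Cu-catalysed conjugate addition to this s-cis, pulegone-type enone makes the stereochemically silent C4 gem-dimethyl group and leaves the enolate double bond exactly at C5=C6, where it is stored as the silyl enol ether.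

Step 15
Reactants: 25 silyl enol ether
Product: 27 (3S,4R,4aS)-3,4,8,8-tetramethyl-4-[(2,3,5,6-tetramethoxyphenyl)methyl]-2,3,4,4a,5,6,7,8-octahydronaphthalen-1-yl trifluoromethanesulfonate, via caesium enolate 26 (not isolated)
Conditions: CsF, PhNTf2, DME, rt; aq NH4Cl
Reagents that add atoms: N-phenylbis(trifluoromethanesulfonimide) O=S(=O)(N(c1ccccc1)S(=O)(=O)C(F)(F)F)C(F)(F)F
Why: The fluoride-induced desilylation with in situ O-triflation converts the regiodefined enol ether into the enol triflate without an organolithium base that could metalate the arene C–H between two methoxy groups.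

Step 16
Reactants: 27 vinyl triflate
Product: 28 3-{[(1R,2S,8aS)-1,2,5,5-tetramethyl-1,2,3,5,6,7,8,8a-octahydronaphthalen-1-yl]methyl}-1,2,4,5-tetramethoxybenzene
Conditions: Pd(OAc)2 (5 mol %), PPh3, HCO2H, Et3N, DMF, 60 °C
Reagents that add atoms: none
Why: The Pd-catalysed formate hydrogenolysis of the vinyl triflate replaces OTf by H with the double bond fixed at C5=C6, so no olefin isomer can arise.

Step 17
Reactants: 28 tetramethoxyarene
Product: 29 2,5-dimethoxy-3-{[(1R,2S,8aS)-1,2,5,5-tetramethyl-1,2,3,5,6,7,8,8a-octahydronaphthalen-1-yl]methyl}cyclohexa-2,5-diene-1,4-dione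
Conditions: (NH4)2Ce(NO3)6 (2.5 equiv), MeCN/H2O, 0 °C
Reagents that add atoms: water O
Why: The CAN oxidative demethylation gives a single para-quinone because the two possible para pairs of methoxy groups are symmetry-equivalent, and the hindered trisubstituted olefin is not attacked.

Step 18
Reactants: 29 dimethoxyquinone
Product: 31 2-hydroxy-5-methoxy-3-{[(1R,2S,8aS)-1,2,5,5-tetramethyl-1,2,3,5,6,7,8,8a-octahydronaphthalen-1-yl]methyl}cyclohexa-2,5-diene-1,4-dione (target), via potassium quinonate 30 (not isolated)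
Conditions: KOH, MeOH/H2O, rt → 50 °C; then 1 M HCl, 0 °C
Reagents that add atoms: potassium hydroxide [K+].[OH-]
Why: In this addition–elimination (vinylogous ester saponification) hydroxide should replace the methoxy group next to the bulky side chain, which is twisted out of conjugation, and the resulting hydroxyquinone anion resists a second attack, while basic medium spares the acid-sensitive olefin.

## Compound list

1 | (R)-(−)-carvone | CC1=CC[C@H](CC1=O)C(C)=C | starting material
2 | 2-(3-chloropropyl)-2-methyl-1,3-dioxolane | CC1(CCCCl)OCCO1 | starting material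
3 | [3-(2-methyl-1,3-dioxolan-2-yl)propyl]magnesium chloride | CC1(CCC[Mg]Cl)OCCO1 | intermediate
4 | (3R,5R) TMS enol ether of the carvone conjugate adduct | CC1=C(O[Si](C)(C)C)C[C@H](C(C)=C)C[C@H]1CCCC2(C)OCCO2 | intermediate
5 | lithium enolate corresponding to 4 | CC1=C([O-])C[C@H](C(C)=C)C[C@H]1CCCC2(C)OCCO2.[Li+] | intermediate
6 | (3R,5R) enol triflate | CC1=C(OS(=O)(=O)C(F)(F)F)C[C@H](C(C)=C)C[C@H]1CCCC2(C)OCCO2 | intermediate
7 | (3R,5R) methyl cyclohexenecarboxylate | CC1=C(C(=O)OC)C[C@H](C(C)=C)C[C@H]1CCCC2(C)OCCO2 | intermediate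
8 | 5-(1-hydroperoxy-1-methoxyethyl) ester | CC1=C(C(=O)OC)C[C@H](C(C)(OC)OO)C[C@H]1CCCC2(C)OCCO2 | intermediate
9 | 5-[1-(acetylperoxy)-1-methoxyethyl] ester | CC1=C(C(=O)OC)C[C@H](C(C)(OC)OOC(C)=O)C[C@H]1CCCC2(C)OCCO2 | intermediate
10 | (3R,5R) 5-acetoxy ester | CC1=C(C(=O)OC)C[C@H](OC(C)=O)C[C@H]1CCCC2(C)OCCO2 | intermediate
11 | (1R,5R) diol | CC1=C(CO)C[C@H](O)C[C@H]1CCCC2(C)OCCO2 | intermediate
12 | (1R,5R) allylic bromide | CC1=C(CBr)C[C@H](O)C[C@H]1CCCC2(C)OCCO2 | intermediate
13 | 1,2,4,5-tetramethoxybenzene | COc1cc(OC)c(OC)cc1OC | starting material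
14 | (2,3,5,6-tetramethoxyphenyl)lithium | COc1cc(OC)c(OC)c([Li])c1OC | intermediate
15 | lithium (dimethylamino)(2,3,5,6-tetramethoxyphenyl)methanolate | COc1cc(OC)c(OC)c(C([O-])N(C)C)c1OC.[Li+] | intermediate
16 | 2,3,5,6-tetramethoxybenzaldehyde | COc1cc(OC)c(OC)c(C=O)c1OC | intermediate
17 | allylindium dibromide from 12 (RInBr2 component of the sesquihalide) | CC1=C(C[In](Br)Br)C[C@H](O)C[C@H]1CCCC2(C)OCCO2 | intermediate
18 | (1R,3R,4S) homoallylic alcohol with exocyclic methylene | COc1cc(OC)c(OC)c(C(O)[C@@]2(C)[C@H](CCCC3(C)OCCO3)C[C@@H](O)CC2=C)c1OC | intermediate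
19 | (1S,3R,4R,5S) hydrogenated ketal diol | COc1cc(OC)c(OC)c(C(O)[C@@]2(C)[C@H](CCCC3(C)OCCO3)C[C@@H](O)C[C@@H]2C)c1OC | intermediate
20 | (1R,2R,3S,5S) keto diol | COc1cc(OC)c(OC)c(C(O)[C@@]2(C)[C@H](CCCC(C)=O)C[C@@H](O)C[C@@H]2C)c1OC | intermediate
21 | (1R,2R,3S,5S) hydroxy ketone with ArCH2 | COc1cc(OC)c(OC)c(C[C@@]2(C)[C@H](CCCC(C)=O)C[C@@H](O)C[C@@H]2C)c1OC | intermediate
22 | (3R,4R,5S) diketone | COc1cc(OC)c(OC)c(C[C@@]2(C)[C@H](CCCC(C)=O)CC(=O)C[C@@H]2C)c1OC | intermediate
23 | fused ketol (8-hydroxy-8-methyl decalone) | COc1cc(OC)c(OC)c(C[C@@]2(C)[C@@H]3CCCC(C)(O)C3C(=O)C[C@@H]2C)c1OC | intermediate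
24 | (3S,4R,4aS) tetrasubstituted enone | COc1cc(OC)c(OC)c(C[C@@]2(C)[C@@H]3CCCC(C)=C3C(=O)C[C@@H]2C)c1OC | intermediate
25 | (3S,4R,4aS) TMS enol ether with gem-dimethyl | COc1cc(OC)c(OC)c(C[C@@]2(C)[C@@H]3CCCC(C)(C)C3=C(O[Si](C)(C)C)C[C@@H]2C)c1OC | intermediate
26 | caesium enolate corresponding to 25 | COc1cc(OC)c(OC)c(C[C@@]2(C)[C@@H]3CCCC(C)(C)C3=C([O-])C[C@@H]2C)c1OC.[Cs+] | intermediate
27 | (3S,4R,4aS) vinyl triflate | COc1cc(OC)c(OC)c(C[C@@]2(C)[C@@H]3CCCC(C)(C)C3=C(OS(=O)(=O)C(F)(F)F)C[C@@H]2C)c1OC | intermediate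
28 | (1R,2S,8aS) tetramethoxyarene decalin | COc1cc(OC)c(OC)c(C[C@@]2(C)[C@@H]3CCCC(C)(C)C3=CC[C@@H]2C)c1OC | intermediate
29 | (1R,2S,8aS) 2,5-dimethoxyquinone | COC1=CC(=O)C(OC)=C(C[C@@]2(C)[C@@H]3CCCC(C)(C)C3=CC[C@@H]2C)C1=O | intermediate
30 | potassium salt of the target | COC1=CC(=O)C([O-])=C(C[C@@]2(C)[C@@H]3CCCC(C)(C)C3=CC[C@@H]2C)C1=O.[K+] | intermediate
31 | CNP0348245.1 | COC1=CC(=O)C(O)=C(C[C@@]2(C)[C@@H]3CCCC(C)(C)C3=CC[C@@H]2C)C1=O | target

## Step count and risks

Total steps: 18. Longest linear sequence: 17 (steps 1–6 and 8–18; step 7 is the side branch).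

**Step 8.** This is the most likely failure, because two hindered partners must form a quaternary centre and the allylmetal could react through its CH2 end or not at all. The fallback makes the quaternary centre intramolecularly. It sets out from 11 and returns at 18.
- The primary allylic hydroxyl of 11 is alkylated (KH, ICH2SnBu3, THF) to the stannylmethyl ether F2.
- Tin–lithium exchange (n-BuLi, −78 °C) triggers a Still–Wittig [2,3]-rearrangement anti to the C10 chain and gives the neopentyl diol F3.
- TEMPO/PhI(OAc)2 oxidises only the primary alcohol, giving the hydroxy aldehyde F4.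
- Excess aryllithium 14 adds to F4 to give 18.

**Step 14.** This is the second risk, because cuprate addition to a fully substituted enone can stall. The fallback brings in the second methyl as a cyclopropane carbon. It sets out from 24 and returns at 27.
- 1,2-Reduction (NaBH4, CeCl3) gives the allylic alcohol F5.
- Hydroxyl-directed Simmons–Smith cyclopropanation (Et2Zn, CH2I2) gives the cyclopropyl carbinol F6.
- Dess–Martin oxidation gives the cyclopropyl ketone F7.
- Li/NH3 cleaves the external C5–CH2 bond to the gem-dimethyl lithium enolate F8, which PhNTf2 converts into 27.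

**Step 4.** This is the third risk, because the peracetate may fragment instead of rearranging. The fallback separates cleavage from oxygen insertion. It sets out from 7 and returns at 10.
- Lemieux–Johnson cleavage (cat. OsO4, NaIO4, 2,6-lutidine, dioxane/H2O) gives the methyl ketone F1.
- Baeyer–Villiger oxidation (mCPBA, NaHCO3, CH2Cl2), with migration of the secondary ring carbon with retention, gives 10.

## Further compounds

F1 | step 4 | methyl (3R,5R)-5-acetyl-2-methyl-3-[3-(2-methyl-1,3-dioxolan-2-yl)propyl]cyclohex-1-ene-1-carboxylate | CC1=C(C(=O)OC)C[C@H](C(C)=O)C[C@H]1CCCC2(C)OCCO2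
F2 | step 8 | (1R,5R)-4-methyl-5-[3-(2-methyl-1,3-dioxolan-2-yl)propyl]-3-{[(tributylstannyl)methoxy]methyl}cyclohex-3-en-1-ol | CC1=C(COC[Sn](CCCC)(CCCC)CCCC)C[C@H](O)C[C@H]1CCCC2(C)OCCO2
F3 | step 8 | (1R,3R,4S)-4-(hydroxymethyl)-4-methyl-5-methylidene-3-[3-(2-methyl-1,3-dioxolan-2-yl)propyl]cyclohexan-1-ol | OC[C@@]1(C)[C@H](CCCC2(C)OCCO2)C[C@@H](O)CC1=C
F4 | step 8 | (1S,2R,4R)-4-hydroxy-1-methyl-6-methylidene-2-[3-(2-methyl-1,3-dioxolan-2-yl)propyl]cyclohexane-1-carbaldehyde | O=C[C@@]1(C)[C@H](CCCC2(C)OCCO2)C[C@@H](O)CC1=C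
F5 | step 14 | allylic alcohol from 1,2-reduction of 24 (C6 carbinol epimers) | COc1cc(OC)c(OC)c(C[C@@]2(C)[C@@H]3CCCC(C)=C3C(O)C[C@@H]2C)c1OC
F6 | step 14 | C4,C5-methano (cyclopropyl) carbinol | COc1cc(OC)c(OC)c(C[C@@]2(C)[C@@H]3CCCC4(C)CC34C(O)C[C@@H]2C)c1OC
F7 | step 14 | C4,C5-methano (cyclopropyl) ketone | COc1cc(OC)c(OC)c(C[C@@]2(C)[C@@H]3CCCC4(C)CC34C(=O)C[C@@H]2C)c1OC
F8 | step 14 | lithium enolate with C4 gem-dimethyl group | COc1cc(OC)c(OC)c(C[C@@]2(C)[C@@H]3CCCC(C)(C)C3=C([O-])C[C@@H]2C)c1OC.[Li+]
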